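The chain (C1 = ketone carbon, C13 = carbinol) is cut at the C10–C11 methylene–methylene bond. The key step exploits the 1,3-relationship between C11 and the C13 oxygen: C12, C13 and that oxygen are read as an oxirane ring, C11 as a one-carbon phosphorus ylide. In one pot, methylenetriphenylphosphorane opens (S)-2-propyloxirane and the resulting γ-oxido ylide olefinates the C10 aldehyde of a tri-O-benzyl acylphloroglucinol fragment. Three components are thereby joined, C11–C12 and C10=C11 are formed, and the C13 hydroxyl appears unprotected with the epoxide's configuration. The ortho,ortho'-dioxygenated benzene ring shields the C1 ketone. Hydrogenation then saturates C10=C11 and frees the phenols.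

Key step: step 3

Remark: the chain is numbered from the ketone carbon (C1) to the terminal methyl (C16), and the target is the (13S) isomer. 1,3,5-Tris(benzyloxy)benzene and (S)-2-propyloxirane are taken as catalogue compounds.

Step 1
Reactants: 1 1,3,5-tris(benzyloxy)benzene; 2 undec-10-enoic acid
Product: 4 1-[2,4,6-tris(benzyloxy)phenyl]undec-10-en-1-one, via mixed anhydride 3 (not isolated)
Conditions: 2, TFAA (1.1 equiv), CH2Cl2, 0 °C; then 1, 0 °C → rt
Reagents that add atoms: none
Why: Friedel–Crafts acylation through the mixed carboxylic–trifluoroacetic anhydride; the three equivalent ring positions of the trialkoxyarene are nucleophilic enough to react without a Lewis acid, which spares the benzyl ethers and the terminal alkene, and the ketone formed deactivates the ring against a second acylation.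

Step 2
Reactants: 4 1-[2,4,6-tris(benzyloxy)phenyl]undec-10-en-1-one
Product: 6 10-oxo-10-[2,4,6-tris(benzyloxy)phenyl]decanal, via vicinal diol 5 (not isolated)
Conditions: OsO4 (cat.), NaIO4, 2,6-lutidine, 1,4-dioxane/H2O (3:1), rt
Reagents that add atoms: osmium tetroxide, O=[Os](=O)(=O)=O (transfers the oxygen that ends as the aldehyde oxygen; re-oxidised by sodium periodate, [Na+].[O-]I(=O)(=O)=O, in water, O)
Why: Lemieux–Johnson oxidation; the monosubstituted C10=C11 alkene is the only site for dihydroxylation, periodate cleaves the 1,2-diol to the C10 aldehyde with loss of C11, and the lutidine buffer limits over-oxidation while ketone and benzyl ethers stay inert.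

Step 3
Reactants: 6 10-oxo-10-[2,4,6-tris(benzyloxy)phenyl]decanal; 7 methyltriphenylphosphonium bromide; 8 (S)-2-propyloxirane
Product: 12 (13S)-13-hydroxy-1-[2,4,6-tris(benzyloxy)phenyl]hexadec-10-en-1-one (E/Z mixture), via methylenetriphenylphosphorane 9 (not isolated), via oxaphospholane 10 (not isolated), via γ-oxido ylide 11 (not isolated)
Conditions: 7, n-BuLi (1 equiv), THF, 0 °C; 8, 0 °C → rt; n-BuLi (1 equiv), −78 → 0 °C; 6 (limiting), −78 °C → rt; H2O
Reagents that add atoms: none
Why: Wittig olefination through a γ-oxido ylide (epoxide/methylene ylide/aldehyde three-component union): ylide 9 opens oxirane 8 by SN2 attack at its unsubstituted carbon to a betaine that rests as oxaphospholane 10, a second equivalent of n-BuLi removes a P–CH2 proton to give ylide 11, and 11 adds to the aldehyde of 6 to give an oxaphosphetane that collapses to the C10=C11 alkene and triphenylphosphine oxide. The closest known reaction type is the Wittig reaction of oxido-substituted phosphorus ylides with aldehydes, which tends to favour the E-alkene; the geometry is immaterial because both isomers converge in step 4. No ring of the product is closed; the oxaphospholane (O→P addition) and the oxaphosphetane ([2+2]) are transient. No new stereocentre is formed: C13 is the oxirane stereocentre, its C–O bond is never broken, and its (S) configuration passes unchanged into 12. The step needs regioselective opening at the CH2 of the oxirane, secured by the monosubstitution of 8, and chemoselective olefination of the aldehyde in the presence of the C1 ketone, secured by the two ortho-benzyloxy groups that twist and shield the aryl ketone and by adding 6 last, at −78 °C, when no free n-BuLi remains.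

Step 4
Reactants: 12 (13S)-13-hydroxy-1-[2,4,6-tris(benzyloxy)phenyl]hexadec-10-en-1-one (E/Z mixture)
Product: 14 (13S)-13-hydroxy-1-(2,4,6-trihydroxyphenyl)hexadecan-1-one, via saturated tribenzyl ether 13 (not isolated)
Conditions: H2 (1 atm), 10% Pd/C, EtOAc/MeOH, rt
Reagents that add atoms: none
Why: Heterogeneous catalytic hydrogenation saturates the C10=C11 alkene (both geometric isomers give the same alkane) and hydrogenolyses the three aryl benzyl ethers, while the non-benzylic C13 carbinol and the hydrogen-bonded, electron-rich acylphloroglucinol ketone should not be reduced under these mild conditions, so C13 stays (S).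

Compound list
1 | 1,3,5-tris(benzyloxy)benzene | c1ccc(COc2cc(OCc3ccccc3)cc(OCc3ccccc3)c2)cc1 | starting material
2 | undec-10-enoic acid | C=CCCCCCCCCC(=O)O | starting material
3 | undec-10-enoic trifluoroacetic anhydride (in situ) | C=CCCCCCCCCC(=O)OC(=O)C(F)(F)F | intermediate
4 | 1-[2,4,6-tris(benzyloxy)phenyl]undec-10-en-1-one | C=CCCCCCCCCC(=O)c1c(OCc2ccccc2)cc(OCc2ccccc2)cc1OCc1ccccc1 | intermediate
5 | 10,11-dihydroxy-1-[2,4,6-tris(benzyloxy)phenyl]undecan-1-one (both C10 configurations, in situ) | OCC(O)CCCCCCCCC(=O)c1c(OCc2ccccc2)cc(OCc2ccccc2)cc1OCc1ccccc1 | intermediate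
6 | 10-oxo-10-[2,4,6-tris(benzyloxy)phenyl]decanal | O=CCCCCCCCCC(=O)c1c(OCc2ccccc2)cc(OCc2ccccc2)cc1OCc1ccccc1 | intermediate
7 | methyltriphenylphosphonium bromide | C[P+](c1ccccc1)(c1ccccc1)c1ccccc1.[Br-] | starting material
8 | (S)-2-propyloxirane | CCC[C@H]1CO1 | starting material
9 | methylenetriphenylphosphorane (in situ) | C=P(c1ccccc1)(c1ccccc1)c1ccccc1 | intermediate
10 | (5S)-5-propyl-2,2,2-triphenyl-1,2λ5-oxaphospholane (in situ) | CCC[C@H]1CCP(c2ccccc2)(c2ccccc2)(c2ccccc2)O1 | intermediate
11 | lithium (3S)-1-(triphenyl-λ5-phosphanylidene)hexan-3-olate, the γ-oxido ylide (in situ) | CCC[C@H]([O-])CC=P(c1ccccc1)(c1ccccc1)c1ccccc1.[Li+] | intermediate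
12 | (13S)-13-hydroxy-1-[2,4,6-tris(benzyloxy)phenyl]hexadec-10-en-1-one (E/Z mixture) | CCC[C@H](O)CC=CCCCCCCCCC(=O)c1c(OCc2ccccc2)cc(OCc2ccccc2)cc1OCc1ccccc1 | intermediate
13 | (13S)-13-hydroxy-1-[2,4,6-tris(benzyloxy)phenyl]hexadecan-1-one (in situ) | CCC[C@H](O)CCCCCCCCCCCC(=O)c1c(OCc2ccccc2)cc(OCc2ccccc2)cc1OCc1ccccc1 | intermediate
14 | (13S)-13-hydroxy-1-(2,4,6-trihydroxyphenyl)hexadecan-1-one | CCC[C@H](O)CCCCCCCCCCCC(=O)c1c(O)cc(O)cc1O | target

Total step count: 4
Longest linear sequence: 4 steps (1 → 4 → 6 → 12 → 14)

Steps most likely to fail

Step 3 (key step). The epoxide may be opened only sluggishly or incompletely by the ylide, or the basic γ-oxido ylide may take a proton from the enolisable aldehyde in place of olefinating it. The fallback makes the same C10=C11 bond by olefin cross-metathesis. Setting out from 8, copper-catalysed opening with vinylmagnesium bromide (CuI cat., THF, −30 °C) should give (S)-hept-1-en-4-ol F1. Setting out from 4 (the alkene before cleavage), cross-metathesis with an excess of F1 (second-generation Hoveyda–Grubbs catalyst, CH2Cl2, 40 °C, ethylene purged) should give 12 as an E/Z mixture, where the route is rejoined; step 2 is then not needed.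

Step 1. An ortho-benzyl group may be lost or migrate from oxygen to carbon under the acid formed, or trifluoroacetylation of the arene may compete with transfer of the long-chain acyl group. The fallback builds the ketone by carbonyl addition and oxidation in place of acylation. Setting out from 1, Vilsmeier–Haack formylation (POCl3, DMF; aqueous NaOAc) should give 2,4,6-tris(benzyloxy)benzaldehyde F2. Dec-9-en-1-ylmagnesium bromide F3 (from commercial 10-bromodec-1-ene and Mg, THF) should add to F2 to give racemic 1-[2,4,6-tris(benzyloxy)phenyl]undec-10-en-1-ol F4, and Dess–Martin oxidation (CH2Cl2, rt) should return 4.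

Step 4. Palladium may move the double bond toward C13 with redox isomerisation of the carbinol to a ketone, or the benzylic ketone may be over-reduced during prolonged hydrogenolysis. The fallback separates the two events and removes the benzyl groups without hydrogen. Setting out from 12, diimide reduction (TsNHNH2, NaOAc, DME/H2O, reflux) should give 13, now isolated. BCl3 with pentamethylbenzene as cation scavenger (CH2Cl2, −78 °C) should then cleave the three aryl benzyl ethers and give 14 directly.

Further compounds
F1 | step 3 | (S)-hept-1-en-4-ol | CCC[C@H](O)CC=C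
F2 | step 1 | 2,4,6-tris(benzyloxy)benzaldehyde | O=Cc1c(OCc2ccccc2)cc(OCc2ccccc2)cc1OCc1ccccc1
F3 | step 1 | dec-9-en-1-ylmagnesium bromide | C=CCCCCCCCC[Mg]Br
F4 | step 1 | 1-[2,4,6-tris(benzyloxy)phenyl]undec-10-en-1-ol (racemic) | C=CCCCCCCCCC(O)c1c(OCc2ccccc2)cc(OCc2ccccc2)cc1OCc1ccccc1
F0 | step 4 | none | none
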